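(The rate constants are invented.)

Substrate in this flask starts out going to target 1.6 times as fast as it goes forward into intermediate A, and that ratio moves with the partner. So we ask how much partner makes the lasting exits equal.

substrate 20 mM; partner 30.0 mM; capture agent 1.00 mM; time 20 h

    substrate + partner ⇌ intermediate A (K1 = 67.4 /M, k1 = 0.0261 /M/s)
    substrate → target (k2 = 0.00125 /s)
    intermediate A ⇌ intermediate B (K3 = 1.12, k3 = 4.95 × 10⁻⁴ /s)
    intermediate B → side product (k4 = 7.35 × 10⁻⁴ /s)
    capture agent + intermediate B → trapped intermediate (k5 = 0.0129 /M/s)

- the reaction counts as stopped when no species that holds the substrate changes by six tenths of a point or more over the second half of the time
- run time (flask): 20 h

* the state of affairs at 20 h: stopped, and by what, or still going (all of the substrate has reacted / it is still moving / the partner has run out first / forward and back rates have come level)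
* conversion of substrate at 20 h
* amount of target at 20 h, in percent of the substrate charged

We turn each constant into a time at the charged amounts. Substrate stands on the first rung. With both its forward steps open, its half-life is 0.0947 h.

Next comes intermediate B, slower than substrate, with a half-life of 0.26 h towards side product. Capture would take 15 h, far longer, so we drop it. Intermediate B also falls back to intermediate A, and counting those two exits, 62.4% of what reaches it leaves as side product.

Close beside it stands intermediate A, which returns to substrate or passes on for good, with a half-life of about 0.276 h. The part that passes on for good is 44.4%.

The run is far longer than that. So although binding alone is worth 2.0 at the charged partner, we expect the substrate to be used up, with no level resting point.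

What remains is a branching count, and it needs a steady partner, not a steady state. We call the even partner the amount of partner at which substrate's two lasting exits run equally: the target constant divided by the binding constant times the part that passes on, 108 mM. The even partner over the partner present is a selectivity factor, and the target share is the even partner over the sum of the two.

At the charged partner this gives 78.2%. That share would consume 4.35 mM of partner, and at the partner then left the share is 80.8%. We commit to a target yield between these two.

The forecast gives all of the substrate has reacted, conversion 100% and target 79.5%, reasoning that “roughly half of what enters intermediate A returns to substrate”.

The simulation of this flask gives all of the substrate has reacted, with conversion 100% and target 80.3%, inside our bracket. At 20.0 h, 87% of the charged partner is still there in this flask. We now use the even partner on a neighbour flask, the same but for a charge of 120 mM of partner. Its target share comes to 47.4% at that charge, and to 49.5% at the 92% of partner left at its end. The neighbour flask gives 49.1% of target.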